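The route rests on cutting the bond between C2 of the dihydropyran, the oxygen-bearing quaternary carbon, and the methine C1' of the cyclohexane. Because C2 carries the ring oxygen O1, it can be made a carbanion (a lithiated carbamate), and because the chain O1–C2–C3–C4=C5–C6 maps onto a 2-furyl carbinol, the pyran is carried as a flat 5-methylfuran. The key step, a lithiation–borylation with 1,2-metallate shift between an (S)-furfuryl carbamate and an (S)-cyclohexenyl boronic ester, forms the C2–C1' bond and sets both stereocentres stereospecifically. Achmatowicz ring expansion, anomeric methylation, a bromonium-relay halogenation and a ketone reduction complete the target.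

Key step: step 6

Assumption: 6-methylcyclohex-2-en-1-one is used as the racemate; the C2 epimers of 2 converge in step 2, where that carbon becomes sp2.
Assumption: hemiketal 12 is carried on as the anomeric mixture, since the anomeric carbon becomes the achiral gem-dimethyl carbon in step 8.

Step 1
Reactants: 1 6-methylcyclohex-2-en-1-one (racemic)
Product: 2 (5S)-2-methyl-5-(4,4,5,5-tetramethyl-1,3,2-dioxaborolan-2-yl)cyclohexan-1-one (C2 epimers)
Conditions: B2pin2, CuCl (3 mol%), NaOtBu (cat.), Josiphos-type bisphosphine (enantiomer that gives 5S), MeOH (2 equiv), THF, rt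
Reagents that add atoms: bis(pinacolato)diboron CC1(C)OB(OC1(C)C)B2OC(C)(C)C(C)(C)O2
Why: Copper-catalysed asymmetric conjugate borylation of a cyclic enone, in which the chiral bisphosphine–Cu–Bpin complex selects the enone face and sets the boron-bearing carbon as S, while the epimerisable methyl-bearing carbon needs no control.

Step 2
Reactants: 2 (5S)-2-methyl-5-(pinacolboryl)cyclohexan-1-one
Product: 3 (5S)-2-methyl-5-(4,4,5,5-tetramethyl-1,3,2-dioxaborolan-2-yl)cyclohex-1-en-1-yl trifluoromethanesulfonate
Conditions: Tf2O, 2,6-di-tert-butyl-4-methylpyridine, CH2Cl2, 0 °C → rt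
Reagents that add atoms: trifluoromethanesulfonic anhydride O=S(=O)(OS(=O)(=O)C(F)(F)F)C(F)(F)F
Why: Triflation under non-basic, equilibrating conditions should give the thermodynamic, more substituted enol triflate (C1=C2 bearing the methyl group), which erases the uncontrolled C2 centre and fixes the alkene position relative to the boron-bearing stereocentre, the alkyl pinacol boronate being inert to Tf2O.

Step 3
Reactants: 3 enol triflate
Product: 4 2-[(1S)-4-methylcyclohex-3-en-1-yl]-4,4,5,5-tetramethyl-1,3,2-dioxaborolane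
Conditions: Pd(OAc)2 (5 mol%), PPh3, HCO2H, Bu3N, DMF, 60 °C
Reagents that add atoms: none
Why: Palladium-catalysed formate reduction of an enol triflate (oxidative addition, formate-to-hydride exchange, reductive elimination) replaces OTf by H without moving the trisubstituted alkene and without touching the secondary C–B bond.

Step 4
Reactants: 5 1-(5-methylfuran-2-yl)ethan-1-one
Product: 6 (1S)-1-(5-methylfuran-2-yl)ethan-1-ol
Conditions: RuCl(p-cymene)[(S,S)-TsDPEN] (0.5 mol%), HCO2H/Et3N (5:2), rt
Reagents that add atoms: none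
Why: Noyori–Ikariya asymmetric transfer hydrogenation of a heteroaryl methyl ketone, in which the (S,S)-catalyst delivers hydride through its six-membered transition state to give the S carbinol, as it does with acetophenone.

Step 5
Reactants: 6 (1S)-1-(5-methylfuran-2-yl)ethan-1-ol
Product: 7 (1S)-1-(5-methylfuran-2-yl)ethyl N,N-diisopropylcarbamate
Conditions: iPr2NCOCl, Et3N, CH2Cl2, reflux
Reagents that add atoms: N,N-diisopropylcarbamoyl chloride CC(C)N(C(C)C)C(Cl)=O
Why: O-Carbamoylation of the secondary alcohol leaves the stereocentre untouched and installs the group that directs the lithiation and serves as the leaving group in step 6.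

Step 6
Reactants: 7 (1S)-1-(5-methylfuran-2-yl)ethyl N,N-diisopropylcarbamate, 4 2-[(1S)-4-methylcyclohex-3-en-1-yl]-4,4,5,5-tetramethyl-1,3,2-dioxaborolane
Product: 11 (1R)-1-[(1S)-4-methylcyclohex-3-en-1-yl]-1-(5-methylfuran-2-yl)ethan-1-ol, via lithiated carbamate 8 (not isolated), via boronate complex 9 (not isolated), via tertiary boronic ester 10 (not isolated)
Conditions: s-BuLi, Et2O, −78 °C; then 4, −78 °C; then MgBr2·OEt2, MeOH, −78 °C → rt; then NaOH, H2O2, THF, 0 °C → rt
Reagents that add atoms: hydrogen peroxide OO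
Why: The carbamate directs s-BuLi to the furfurylic C–H and gives, with retention, the configurationally stable α-oxy organolithium 8 (the future pyran C2 as a carbanion), which adds with retention to the boron of 4 to give ate complex 9. On warming, a stereospecific 1,2-metallate shift moves the cyclohexenyl carbon from boron with retention, anti to the departing carbamate, so the new C–C bond forms with inversion at the carbinol carbon and leaves tertiary boronic ester 10, which alkaline H2O2 oxidises with retention. The closest known reaction type is the lithiation–borylation (Matteson-type homologation) of secondary benzylic carbamates with secondary alkyl boronic esters; no ring is closed. The quaternary centre (R) is dictated by the S carbamate from step 4 and the ring methine (S) by the boronate from step 1, so the vicinal pair is formed stereospecifically and does not depend on a facial preference. The step needs migration to outrun dissociation of the hindered ate complex, which MgBr2/MeOH should secure, and α-lithiation instead of ring lithiation, which the coordinating carbamate and the blocked furan 5-position should secure.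

Step 7
Reactants: 11 (1R)-1-[(1S)-4-methylcyclohex-3-en-1-yl]-1-(5-methylfuran-2-yl)ethan-1-ol
Product: 12 (2R)-6-hydroxy-2,6-dimethyl-2-[(1S)-4-methylcyclohex-3-en-1-yl]-2H-pyran-3(6H)-one (anomeric mixture)
Conditions: NBS (1.05 equiv), NaHCO3, NaOAc, THF/H2O (4:1), 0 °C
Reagents that add atoms: water O
Why: Achmatowicz rearrangement, the oxidative ring expansion of a 2-furyl carbinol to a 6-hydroxy-2H-pyran-3(6H)-one, in which the electron-rich furan should react far faster than the trisubstituted ring alkene and the quaternary C2 is untouched.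

Step 8
Reactants: 12 (2R)-6-hydroxy-2,6-dimethyl-2-[(1S)-4-methylcyclohex-3-en-1-yl]-2H-pyran-3(6H)-one
Product: 13 (2R)-2,6,6-trimethyl-2-[(1S)-4-methylcyclohex-3-en-1-yl]-2H-pyran-3(6H)-one
Conditions: AlMe3 (4 equiv), TMSOTf (0.2 equiv), CH2Cl2, −78 → −20 °C
Reagents that add atoms: trimethylaluminium C[Al](C)C
Why: SN1-type anomeric substitution, analogous to the Kishi reduction of Achmatowicz hemiketals, exchanges the hemiketal oxygen for a methyl group from aluminium and creates the achiral gem-dimethyl carbon C6, while the hindered enone carbonyl and the ring alkene should survive at low temperature.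

Step 9
Reactants: 13 (2R)-2,6,6-trimethyl-2-[(1S)-4-methylcyclohex-3-en-1-yl]-2H-pyran-3(6H)-one
Product: 14 (2R)-2,6,6-trimethyl-2-[(1R,3S,6S)-6-methyl-7-oxabicyclo[4.1.0]heptan-3-yl]-2H-pyran-3(6H)-one (oxirane oxygen trans to the pyranyl group)
Conditions: Shi ketone (D-fructose-derived, 30 mol%), Oxone, K2CO3, Bu4NHSO4, MeCN/dimethoxymethane/aq. buffer (pH 10.5), 0 °C
Reagents that add atoms: potassium peroxymonosulfate [K+].[O-]S(=O)(=O)OO
Why: Shi epoxidation is reagent-controlled, so the chiral dioxirane should epoxidise the electron-rich trisubstituted ring alkene (the enone alkene is inert) on the face anti to the pyranyl group, in the same facial sense as with 1-phenylcyclohexene.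

Step 10
Reactants: 14 epoxide
Product: 15 (2R)-2-[(1S,3R,4R)-4-bromo-3-hydroxy-4-methylcyclohexyl]-2,6,6-trimethyl-2H-pyran-3(6H)-one
Conditions: anhydrous HBr (1.05 equiv), CH2Cl2, −78 °C
Reagents that add atoms: hydrogen bromide Br
Why: Acid-mediated epoxide opening in which Markovnikov attack at the tertiary carbon and the Fürst–Plattner (trans-diaxial) rule coincide for this epoxide with the pyranyl group equatorial, so bromide enters the tertiary carbon with inversion and the hydroxyl stays axial on the secondary carbon.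

Step 11
Reactants: 15 bromohydrin
Product: 18 (2R)-2-[(1S,3S,4S)-3-bromo-4-chloro-4-methylcyclohexyl]-2,6,6-trimethyl-2H-pyran-3(6H)-one, via chlorosulfite 16 (not isolated), via bromonium chloride 17 (not isolated)
Conditions: SOCl2 (1.5 equiv), CH2Cl2, 0 °C → rt
Reagents that add atoms: thionyl chloride ClS(Cl)=O
Why: Deoxychlorination with neighbouring-group participation, in which the axial chlorosulfite group of 16 is expelled by the antiperiplanar axial bromine to give bromonium ion 17 on the ring face cis to the pyranyl group and chloride opens it anti at the tertiary carbon (Markovnikov control), so that bromine ends on the secondary and chlorine on the tertiary carbon, trans to each other and both equatorial after ring flip.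

Step 12
Reactants: 18 (2R)-2-[(1S,3S,4S)-3-bromo-4-chloro-4-methylcyclohexyl]-2,6,6-trimethyl-2H-pyran-3(6H)-one
Product: 19 (2R,3R)-2-[(1S,3S,4S)-3-bromo-4-chloro-4-methylcyclohexyl]-2,6,6-trimethyl-3,6-dihydro-2H-pyran-3-ol
Conditions: (S)-2-methyl-CBS-oxazaborolidine (20 mol%), catecholborane, toluene, −78 → −40 °C
Reagents that add atoms: none
Why: Corey–Bakshi–Shibata reduction under reagent control, in which, with the quaternary C2 as the large and the vinyl carbon as the small carbonyl substituent, the (S)-catalyst should deliver hydride to the face of the 2-methyl group and give the 3R alcohol (hydroxyl cis to the cyclohexyl group), a result not expected from small uncatalysed hydrides that approach anti to the pseudoaxial 2-methyl group.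

Compound list

1 | 6-methylcyclohex-2-en-1-one (racemic) | CC1CCC=CC1=O | starting material
2 | (5S)-2-methyl-5-(4,4,5,5-tetramethyl-1,3,2-dioxaborolan-2-yl)cyclohexan-1-one (C2 epimers) | CC1(C)OB(OC1(C)C)[C@H]2CCC(C)C(=O)C2 | intermediate
3 | (5S)-2-methyl-5-(4,4,5,5-tetramethyl-1,3,2-dioxaborolan-2-yl)cyclohex-1-en-1-yl trifluoromethanesulfonate | CC1(C)OB(OC1(C)C)[C@H]2CCC(C)=C(OS(=O)(=O)C(F)(F)F)C2 | intermediate
4 | 2-[(1S)-4-methylcyclohex-3-en-1-yl]-4,4,5,5-tetramethyl-1,3,2-dioxaborolane | CC1(C)OB(OC1(C)C)[C@H]2CCC(C)=CC2 | intermediate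
5 | 1-(5-methylfuran-2-yl)ethan-1-one | CC(=O)c1ccc(C)o1 | starting material
6 | (1S)-1-(5-methylfuran-2-yl)ethan-1-ol | Cc1ccc(o1)[C@H](C)O | intermediate
7 | (1S)-1-(5-methylfuran-2-yl)ethyl N,N-diisopropylcarbamate | Cc1ccc(o1)[C@H](C)OC(=O)N(C(C)C)C(C)C | intermediate
8 | (1S)-1-lithio-1-(5-methylfuran-2-yl)ethyl N,N-diisopropylcarbamate (not isolated) | Cc1ccc(o1)[C@]([Li])(C)OC(=O)N(C(C)C)C(C)C | intermediate
9 | lithium boronate (ate) complex of 8 with 4 (not isolated) | [Li+].Cc1ccc(o1)[C@](C)(OC(=O)N(C(C)C)C(C)C)[B-]2(OC(C)(C)C(C)(C)O2)[C@H]3CCC(C)=CC3 | intermediate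
10 | 2-{(1S)-1-[(1S)-4-methylcyclohex-3-en-1-yl]-1-(5-methylfuran-2-yl)ethyl}-4,4,5,5-tetramethyl-1,3,2-dioxaborolane (not isolated) | Cc1ccc(o1)[C@@](C)([C@H]2CCC(C)=CC2)B3OC(C)(C)C(C)(C)O3 | intermediate
11 | (1R)-1-[(1S)-4-methylcyclohex-3-en-1-yl]-1-(5-methylfuran-2-yl)ethan-1-ol | Cc1ccc(o1)[C@@](C)([C@H]2CCC(C)=CC2)O | intermediate
12 | (2R)-6-hydroxy-2,6-dimethyl-2-[(1S)-4-methylcyclohex-3-en-1-yl]-2H-pyran-3(6H)-one (anomeric mixture) | CC1(O)C=CC(=O)[C@@](C)([C@H]2CCC(C)=CC2)O1 | intermediate
13 | (2R)-2,6,6-trimethyl-2-[(1S)-4-methylcyclohex-3-en-1-yl]-2H-pyran-3(6H)-one | CC1(C)C=CC(=O)[C@@](C)([C@H]2CCC(C)=CC2)O1 | intermediate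
14 | (2R)-2,6,6-trimethyl-2-[(1R,3S,6S)-6-methyl-7-oxabicyclo[4.1.0]heptan-3-yl]-2H-pyran-3(6H)-one | CC1(C)C=CC(=O)[C@@](C)([C@H]2CC[C@]3(C)O[C@@H]3C2)O1 | intermediate
15 | (2R)-2-[(1S,3R,4R)-4-bromo-3-hydroxy-4-methylcyclohexyl]-2,6,6-trimethyl-2H-pyran-3(6H)-one | CC1(C)C=CC(=O)[C@@](C)([C@H]2CC[C@@](C)(Br)[C@H](O)C2)O1 | intermediate
16 | chlorosulfite ester of 15 at the secondary hydroxyl (not isolated) | CC1(C)C=CC(=O)[C@@](C)([C@H]2CC[C@@](C)(Br)[C@H](OS(Cl)=O)C2)O1 | intermediate
17 | bridged bromonium ion (bromine cis to the pyranyl group) as chloride ion pair (not isolated) | CC1(C)C=CC(=O)[C@@](C)([C@H]2CC[C@@]3(C)[Br+][C@H]3C2)O1.[Cl-] | intermediate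
18 | (2R)-2-[(1S,3S,4S)-3-bromo-4-chloro-4-methylcyclohexyl]-2,6,6-trimethyl-2H-pyran-3(6H)-one | CC1(C)C=CC(=O)[C@@](C)([C@H]2CC[C@](C)(Cl)[C@@H](Br)C2)O1 | intermediate
19 | (2R,3R)-2-[(1S,3S,4S)-3-bromo-4-chloro-4-methylcyclohexyl]-2,6,6-trimethyl-3,6-dihydro-2H-pyran-3-ol | CC1(C)C=C[C@@H](O)[C@@](C)([C@H]2CC[C@](C)(Cl)[C@@H](Br)C2)O1 | target

Total step count: 12. Longest linear sequence: 10 steps (steps 1–3 and 6–12); steps 4–5 form the second branch.

Steps most likely to fail

Step 6. The hindered pinacol boronate may form its ate complex reversibly, so that the lithiated carbamate racemises or decomposes before the congested 1,2-migration takes place. The fallback sets out from 4 and changes the boron partner to a smaller one: KHF2 (MeOH/H2O) should give potassium [(1S)-4-methylcyclohex-3-en-1-yl]trifluoroborate F1, and neopentyl glycol with TMSCl (MeCN) should give 5,5-dimethyl-2-[(1S)-4-methylcyclohex-3-en-1-yl]-1,3,2-dioxaborinane F2. The lithiated carbamate 8 from 7 should add to F2 irreversibly to give the neopentyl glycol ate complex F3, which rearranges to the tertiary neopentyl glycol boronic ester F4; oxidation with NaOH/H2O2 comes back to the route at 11.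

Step 11. Chloride may open the bromonium ion at the secondary carbon (the diaxial mode) instead of the tertiary one, or the tertiary bromide may eliminate, so that the halogens end on the wrong carbons or an alkene forms. The fallback sets out from 13 and adds bromine chloride directly across the ring alkene with tetrabutylammonium dichlorobromate (CH2Cl2, −78 °C). Anti, Markovnikov addition should give 18 together with its diaxial diastereomer (2R)-2-[(1S,3R,4R)-3-bromo-4-chloro-4-methylcyclohexyl]-2,6,6-trimethyl-2H-pyran-3(6H)-one F5, which arises from the bromonium ion on the other face and is removed by chromatography; the route is rejoined at 18.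

Step 12. Facial selectivity may be poor if the substrate bias (hydride approach anti to the pseudoaxial 2-methyl group) overrides the catalyst. The fallback sets out from 18: Luche reduction (NaBH4, CeCl3·7H2O, MeOH, −78 °C) should give the C3 epimer (2R,3S)-2-[(1S,3S,4S)-3-bromo-4-chloro-4-methylcyclohexyl]-2,6,6-trimethyl-3,6-dihydro-2H-pyran-3-ol F6. Mitsunobu inversion (4-nitrobenzoic acid, DIAD, PPh3, THF) should give the (2R,3R)-4-nitrobenzoate F7, and methanolysis (K2CO3, MeOH, 0 °C) comes back to the route at 19.

Further compounds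

F1 | step 6 | potassium [(1S)-4-methylcyclohex-3-en-1-yl]trifluoroborate | [K+].F[B-](F)(F)[C@H]1CCC(C)=CC1
F2 | step 6 | 5,5-dimethyl-2-[(1S)-4-methylcyclohex-3-en-1-yl]-1,3,2-dioxaborinane | CC1(C)COB(OC1)[C@H]2CCC(C)=CC2
F3 | step 6 | lithium boronate (ate) complex of 8 with F2 | [Li+].Cc1ccc(o1)[C@](C)(OC(=O)N(C(C)C)C(C)C)[B-]2(OCC(C)(C)CO2)[C@H]3CCC(C)=CC3
F4 | step 6 | 5,5-dimethyl-2-{(1S)-1-[(1S)-4-methylcyclohex-3-en-1-yl]-1-(5-methylfuran-2-yl)ethyl}-1,3,2-dioxaborinane | Cc1ccc(o1)[C@@](C)([C@H]2CCC(C)=CC2)B3OCC(C)(C)CO3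
F5 | step 11 | (2R)-2-[(1S,3R,4R)-3-bromo-4-chloro-4-methylcyclohexyl]-2,6,6-trimethyl-2H-pyran-3(6H)-one | CC1(C)C=CC(=O)[C@@](C)([C@H]2CC[C@@](C)(Cl)[C@H](Br)C2)O1
F6 | step 12 | (2R,3S)-2-[(1S,3S,4S)-3-bromo-4-chloro-4-methylcyclohexyl]-2,6,6-trimethyl-3,6-dihydro-2H-pyran-3-ol | CC1(C)C=C[C@H](O)[C@@](C)([C@H]2CC[C@](C)(Cl)[C@@H](Br)C2)O1
F7 | step 12 | (2R,3R)-2-[(1S,3S,4S)-3-bromo-4-chloro-4-methylcyclohexyl]-2,6,6-trimethyl-3,6-dihydro-2H-pyran-3-yl 4-nitrobenzoate | CC1(C)C=C[C@@H](OC(=O)c3ccc(cc3)[N+](=O)[O-])[C@@](C)([C@H]2CC[C@](C)(Cl)[C@@H](Br)C2)O1
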